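Start from the balance of Friday's flask: once substrate has gone, bis adduct is the charge minus side product and minus unfinished mono adduct, so reckon these two small terms instead of the large one.

the same everywhere: substrate 0.50 M
- epsilon: reagent 0.59 M; run made earlier
- eta: reagent 1.9 M; run made earlier
- Tuesday's: reagent 0.400 M; time 2.0 d
- Friday's: reagent 1.50 M; time 2.0 d
- Monday's: reagent 1.25 M; time 2.0 d

| run | time / h | bis adduct / % | substrate / % |
|---|---|---|---|
| epsilon | 5.00 | 5.6 | 46.9 |
| epsilon | 10.0 | 9.5 | 29.9 |
| epsilon | 15.0 | 13.2 | 19.5 |
| epsilon | 20.0 | 13.8 | 16.0 |
| epsilon | 25.0 | 16.1 | 11.2 |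
| epsilon | 30.0 | 14.9 | 10.3 |
| eta | 5.00 | 37.7 | 6.1 |
| eta | 10.0 | 60.0 | 0.8 |
| eta | 15.0 | 74.6 | 0 |
| eta | 20.0 | 83.2 | 0 |
| eta | 25.0 | 87.5 | 0 |
| eta | 30.0 | 88.9 | 0 |

(scatter of a reading: 1 percentage point)

* which of these holds the largest part of the substrate at the end of Tuesday's (bis adduct / mono adduct / substrate)
* which of these holds the largest part of the substrate at the end of Friday's (bis adduct / mono adduct / substrate)
* which of these holds the largest part of the substrate at the end of Monday's (bis adduct / mono adduct / substrate)
* how much bis adduct is there at the end of Friday's, in percent of the substrate charged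

- percent here means substrate units held: one side product counts as two
- steps thought possible: substrate + bis adduct -> side product; substrate + reagent -> mono adduct; reagent + mono adduct -> bis adduct

Read both terms from the eta run. From 15.0 h to 20.0 h its bis adduct climbs 8.6 percentage points, then 4.3 points by 25.0 h, a shrink factor of 0.500 per 5.00 h. Continue that series: 4.30% is still to come, and the ceiling is 91.8%. Book the remaining 8.20% as side product.

Side product needs substrate and bis adduct together, so assume its share scales with charged [substrate]/[reagent]. Call the share per unit of that ratio the toll coefficient, an empirical number read from the eta run: 0.312. Friday's toll is 10.4%.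

For the mono adduct, compare [reagent] beyond two equivalents: 0.500 M on Friday's against 0.900 M in eta. Friday's 2.0 d then equals 26.7 h of eta, leaving 3.41% unfinished. Bis adduct stands at 86.2%.

The weak link is the ceiling, drawn from readings scattered by 1 point. Redo it from the readings at 10.0 h, 20.0 h and 30.0 h: the ceiling becomes 90.8%, and the toll rises by 1.3 points. Commit to slightly below the first figure.

The forecast gives mono adduct for Tuesday's, bis adduct for Friday's, bis adduct for Monday's, and 87% for Friday's bis adduct, somewhat above mine, with the side step “costing a few percent”.

The flasks give mono adduct, bis adduct, bis adduct and 86.9%.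

    substrate + bis adduct → side product (k = 9.70 × 10⁻⁵ /M/s)
    substrate + reagent → mono adduct (k = 9.40 × 10⁻⁵ /M/s)
    reagent + mono adduct → bis adduct (k = 3.20 × 10⁻⁵ /M/s)

Friday's flask holds 10.2% side product against the toll of 10.4%, and 2.84% mono adduct against the reckoned 3.41%. Now take a neighbour of Friday's flask, charged with 0.20 M substrate and otherwise the same. Its toll is 4.15%, and its clock leaves 0.0404% mono adduct. That flask ends with 3.71% side product, 0.247% mono adduct and 96.0% bis adduct.

The data come from a simulation for substances that don't exist; scatter was added.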